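**Retrosynthetic overview**
- The N–CH3 bond (C–N) is cut last: the target comes from 2,3,6-tribromo-1H-indole and MeI.
- Key cut, N1–C2 (C–N): the pyrrole ring opens to 4-bromo-1-(2,2-dibromovinyl)-2-nitrobenzene. In the forward direction the reduced nitro nitrogen closes onto the CBr2 carbon and one bromine moves from C2 to C3. Both pyrrole bromines therefore come from one CBr2 unit.
- The C2=C3 alkene comes from 4-bromo-2-nitrobenzaldehyde and CBr4 (Ramirez olefination).
- Ring order: the benzene ring is bought with the C6 bromine in place, and the pyrrole ring is formed second and last. No electrophilic bromination is needed.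

Assumption: the target is planar and has no stereocentre, so the given SMILES is its only stereoisomer and no enantiocontrol is required.

**Route**

Step 1
Reactants: 1 4-bromo-2-nitrobenzaldehyde
Product: 2 4-bromo-1-(2,2-dibromovinyl)-2-nitrobenzene
Conditions: CBr4 (1.5 equiv), PPh3 (3.0 equiv), CH2Cl2, 0 °C to rt, 1 h
Reagents that add atoms: carbon tetrabromide, BrC(Br)(Br)Br
Why: Ramirez gem-dibromoolefination (first stage of the Corey–Fuchs sequence), in which Ph3P=CBr2 made from CBr4 and PPh3 undergoes a Wittig reaction with the electron-poor aldehyde while the nitro group and aryl bromide stay inert at 0 °C; no stereocentre is formed.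

Step 2
Reactants: 2 4-bromo-1-(2,2-dibromovinyl)-2-nitrobenzene
Product: 6 2,3,6-tribromo-1H-indole, via 4-bromo-1-(2,2-dibromovinyl)-2-nitrosobenzene 3 (not isolated), via 2,2,6-tribromo-2H-indole 1-oxide 4 (not isolated), via 2,3,6-tribromo-1-hydroxyindole 5 (not isolated)
Conditions: TiCl3 (ca. 20% aq. solution in dilute HCl, 4.5 equiv, added over 1 h), NH4OAc (2.5 M aq., 20 equiv), acetone, N2, rt, 2 h
Reagents that add atoms: none
Why: Proposed new method: trivalent titanium reduces the nitro group of 2 to nitrosoarene 3, which closes by a five-atom, six-electron electrocyclisation onto the CBr2 terminus (N1–C2 bond) to give 4 with benzylic cation character at C3; one geminal bromine bridges to that centre and shifts from C2 to C3 (bromonium-type 1,2-shift, driven by C2=N formation and re-aromatisation of the benzene ring), loss of the C3 proton gives 5, and two more equivalents of TiCl3 cleave the N–O bond to give 6, while aryl and vinyl C–Br bonds are far too hard to reduce with TiCl3 at rt; the closest known reaction type is the TiCl3-promoted (and Cadogan–Sundberg) reductive cyclisation of β,β-disubstituted 2-nitrostyrenes, where a carbon group makes the same C2-to-C3 shift, but a halogen as migrating group and a gem-dibromovinyl nitroarene as substrate have not been shown (these nitroarenes have only been reduced to anilines), and support for the bromine shift comes from the AuCl3-catalysed cycloisomerisation of bromoallenyl ketones to 3-bromofurans; no stereocentre remains in 6.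

Step 3
Reactants: 6 2,3,6-tribromo-1H-indole
Product: 7 2,3,6-tribromo-1-methyl-1H-indole
Conditions: MeI (1.3 equiv), K2CO3 (2.0 equiv), DMF, 0 °C to rt, 2 h, in the dark
Reagents that add atoms: iodomethane, CI
Why: K2CO3-mediated SN2 N-methylation, in which the two pyrrole bromines make N–H acidic enough for carbonate, C3 is blocked so only nitrogen is alkylated, and all three C–Br bonds are inert to carbonate and MeI; no stereocentre is formed.

**Compound list**
1 | 4-bromo-2-nitrobenzaldehyde | O=Cc1ccc(Br)cc1[N+](=O)[O-] | starting material
2 | 4-bromo-1-(2,2-dibromovinyl)-2-nitrobenzene | BrC(Br)=Cc1ccc(Br)cc1[N+](=O)[O-] | intermediate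
3 | 4-bromo-1-(2,2-dibromovinyl)-2-nitrosobenzene | BrC(Br)=Cc1ccc(Br)cc1N=O | intermediate
4 | 2,2,6-tribromo-2H-indole 1-oxide | [O-][N+]1=C2C=C(Br)C=CC2=CC1(Br)Br | intermediate
5 | 2,3,6-tribromo-1-hydroxyindole | On1c(Br)c(Br)c2ccc(Br)cc21 | intermediate
6 | 2,3,6-tribromo-1H-indole | Brc1[nH]c2cc(Br)ccc2c1Br | intermediate
7 | 2,3,6-tribromo-1-methyl-1H-indole | Cn1c(Br)c(Br)c2ccc(Br)cc21 | target

**Totals**
Total step count: 3. Longest linear sequence: 3.

**Steps most likely to fail (ranked)**

Step 2 (the proposed new step). There are three likely failure modes:
- 3 is over-reduced to the aniline before it cyclises.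
- Water is captured at C3 of 4.
- A bromine is lost, giving a 2-bromoindole.

The fallback uses known chemistry, sets out from 2 and comes back at 6. The nitro group is reduced with SnCl2·2H2O in EtOH at reflux to 5-bromo-2-(2,2-dibromovinyl)aniline F1, which is also what over-reduction in step 2 would deliver. The pyrrole ring is then closed by the known intramolecular vinyl C–N coupling with the zerovalent palladium complex Pd(P(t-Bu)3)2 (5 mol %) and K2CO3 in toluene at 100 °C. This catalyst adds to C–Br bonds reversibly, which spares the aryl bromide and the product bromide, and gives 2,6-dibromo-1H-indole F2. NBS (1.0 equiv, DMF, 0 °C) then brominates C3 to give 6.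

Step 3. Compound 6 is sensitive to air, light and base, and may decompose or lose its C3 bromine before it is alkylated. The fallback changes the order of events so that the C3 bromine enters last. It sets out from 2 and comes back at 7. Compound 2 is taken through F1 and F2 as described above. F2 is N-methylated (NaH, MeI, THF, 0 °C) to 2,6-dibromo-1-methyl-1H-indole F3. NBS (1.0 equiv, THF, −78 °C to rt) then brominates the free C3 position and gives 7 directly.

Step 1. The risk is low. Warm PPh3 can attack the nitro group, and removal of the phosphorus by-products can cost material. The fallback avoids phosphorus altogether, sets out from 1 and comes back at 2. Compound 1 is condensed with N2H4·H2O in EtOH at rt to (E)-(4-bromo-2-nitrobenzylidene)hydrazine F4. This hydrazone undergoes the CuCl-catalysed olefination with CBr4 (CuCl 10 mol %, aq. NH3, DMSO, rt), loses nitrogen and gives 2.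

**Further compounds**
F1 | step 2 | 5-bromo-2-(2,2-dibromovinyl)aniline | Nc1cc(Br)ccc1C=C(Br)Br
F2 | step 2 | 2,6-dibromo-1H-indole | Brc1cc2ccc(Br)cc2[nH]1
F3 | step 3 | 2,6-dibromo-1-methyl-1H-indole | Cn1c(Br)cc2ccc(Br)cc21
F4 | step 1 | (E)-(4-bromo-2-nitrobenzylidene)hydrazine | N/N=C/c1ccc(Br)cc1[N+](=O)[O-]
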